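With the ring numbered C1 (OMe), C2=C3, C4 (OBz), C5 (OAc), C6 (OH, CH2OBz), everything rests on cutting C3–C4 and C5–C6. C6 and C3 stand 1,4 across the carbocycle and C6 bears oxygen, so the four-carbon half is a furan whose ring oxygen becomes the C6 hydroxyl and whose 3-methoxy group is the C1 methoxy; the two-carbon half is an (E)-β-acetoxyvinyl phenyl ketone. One catalytic asymmetric Diels–Alder reaction closes the carbocycle as a 7-oxanorbornene and sets C4, C5 and C6 with regiochemistry dictated by the methoxy group. Directed reductive opening of the oxygen bridge (C1) and Baeyer–Villiger oxidation of the C4 benzoyl group follow.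

Key step: step 3

Assumption: 3-methoxyfuran is taken as a commercially available starting material; the ring numbering C1–C6 defined above is used for all later compounds.

Step 1
Reactants: 1 3-methoxyfuran
Product: 4 (3-methoxyfuran-2-yl)methyl benzoate, via 2-lithio-3-methoxyfuran 2 (not isolated), via lithium (3-methoxyfuran-2-yl)methanolate 3 (not isolated)
Conditions: n-BuLi, THF, −78 to 0 °C; monomeric CH2O (cracked paraformaldehyde), −78 °C to rt; BzCl, 0 °C; work-up and chromatography on Et3N-deactivated silica
Reagents that add atoms: formaldehyde C=O; benzoyl chloride O=C(Cl)c1ccccc1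
Why: Directed α-lithiation at furan C2 (flanked by the ring oxygen and the methoxy group), hydroxymethylation and in situ O-acylation of the alkoxide should give the ester without isolating the acid-labile furfuryl alcohol; no stereocentre is formed.

Step 2
Reactants: 5 1-phenylprop-2-yn-1-one
Product: 6 (E)-3-oxo-3-phenylprop-1-en-1-yl acetate
Conditions: AcOH, 1,4-diazabicyclo[2.2.2]octane (10 mol %), CH2Cl2, 0 °C to rt
Reagents that add atoms: acetic acid CC(=O)O
Why: Tertiary-amine-catalysed conjugate addition of a carboxylic acid to an ynone should give the β-acyloxy enone as the thermodynamically preferred E isomer through reversible addition–elimination.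

Step 3
Reactants: 4 (3-methoxyfuran-2-yl)methyl benzoate; 6 (E)-3-oxo-3-phenylprop-1-en-1-yl acetate
Product: 7 [(1S,4S,5R,6S)-6-acetoxy-5-benzoyl-2-methoxy-7-oxabicyclo[2.2.1]hept-2-en-1-yl]methyl benzoate (5-endo-benzoyl, 6-exo-acetoxy)
Conditions: 3,3-diphenyl-1-(o-tolyl)tetrahydro-1H,3H-pyrrolo[1,2-c][1,3,2]oxazaborole·HNTf2 (20 mol %, the catalyst antipode that gives 7), CH2Cl2, −78 °C; Et3N quench at −78 °C; used directly
Reagents that add atoms: none
Why: The boron-bound enone and the electron-rich furan should combine in a concerted, asynchronous, suprafacial [4+2] cycloaddition, the closest known reactions being oxazaborolidinium-catalysed Diels–Alder reactions of furan and of 2-silyloxydienes with enones and the endo-selective cycloadditions of 3-alkoxyfurans. The carbocycle C1–C6 closes by cycloaddition across furan C2 and C5, which gives the 7-oxabicyclo[2.2.1]heptene. The 3-methoxy group makes furan C2 (future C6) the most nucleophilic terminus, so it bonds to the acetoxy-bearing β-carbon of the enone (C5) and the benzoyl-bearing carbon becomes C4. C4 and C5 are trans because the E geometry is conserved, and the endo rule places the coordinated benzoyl group anti to the oxygen bridge and the acetoxy group exo, which fixes both centres relative to C6 and C3. The absolute sense comes from the catalyst shielding one enone face (α-C–H···O binding model; one calibration run settles the choice of catalyst enantiomer). The step needs regio-, endo- and facial selectivity together, and low temperature with a basic quench because the adduct is a bridged vinylogous ketal that can revert or ionise.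

Step 4
Reactants: 7 [(1S,4S,5R,6S)-6-acetoxy-5-benzoyl-2-methoxy-7-oxabicyclo[2.2.1]hept-2-en-1-yl]methyl benzoate
Product: 10 [(1R,2S,3R,6S)-2-acetoxy-3-benzoyl-1-hydroxy-6-methoxycyclohex-4-en-1-yl]methyl benzoate, via oxocarbenium triflate 8 (not isolated), via silyl triflate 9 (not isolated)
Conditions: iPr2Si(H)OTf (from iPr2SiHCl + AgOTf, CH2Cl2, 0 °C), 2,6-di-tert-butyl-4-methylpyridine, CH2Cl2, −78 °C; then HF·pyridine, THF, 0 °C
Reagents that add atoms: none
Why: Proposed new method: the silyl triflate should silylate the bridging oxygen, the C3–O bond then ionises with help from the C1 methoxy group (vinylogous ketal to conjugated oxocarbenium 8), and the Si–H now tethered to the C6 oxygen delivers hydride to C1 through a five-membered transition state on the face of that oxygen, so that H ends cis and OMe trans to the C6 oxygen before HF·pyridine frees the tertiary alcohol; the closest known reactions are Lewis-acid-promoted intramolecular hydrosilylation of (hydridosilyl)oxy ketones and silyl triflate/hydrosilane reductive cleavage of allylic acetals.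

Step 5
Reactants: 10 [(1R,2S,3R,6S)-2-acetoxy-3-benzoyl-1-hydroxy-6-methoxycyclohex-4-en-1-yl]methyl benzoate
Product: 11 [(1R,2S,3R,6S)-2-acetoxy-3-(benzoyloxy)-1-hydroxy-6-methoxycyclohex-4-en-1-yl]methyl benzoate (target)
Conditions: mCPBA, NaHCO3, CH2Cl2, 0 °C to rt
Reagents that add atoms: mCPBA OOC(=O)c1cccc(Cl)c1
Why: In this Baeyer–Villiger oxidation the secondary allylic C4 should migrate in preference to phenyl and with retention, turning the benzoyl group into the C4 benzoate, while the alkene is deactivated by its two allylic electron-withdrawing neighbours.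

Compound list
1 | 3-methoxyfuran | COc1ccoc1 | starting material
2 | 2-lithio-3-methoxyfuran | [Li]c1occc1OC | intermediate
3 | lithium (3-methoxyfuran-2-yl)methanolate | [Li+].[O-]Cc1occc1OC | intermediate
4 | (3-methoxyfuran-2-yl)methyl benzoate | COc1ccoc1COC(=O)c1ccccc1 | intermediate
5 | 1-phenylprop-2-yn-1-one | C#CC(=O)c1ccccc1 | starting material
6 | (E)-3-oxo-3-phenylprop-1-en-1-yl acetate | CC(=O)O/C=C/C(=O)c1ccccc1 | intermediate
7 | [(1S,4S,5R,6S)-6-acetoxy-5-benzoyl-2-methoxy-7-oxabicyclo[2.2.1]hept-2-en-1-yl]methyl benzoate | COC1=C[C@H]2[C@@H](C(=O)c3ccccc3)[C@H](OC(C)=O)[C@]1(COC(=O)c4ccccc4)O2 | intermediate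
8 | ring-opened O-methyl oxocarbenium triflate carrying the C6 O-diisopropylsilyl (Si–H) ether; C4–C6 configured as in 10 | C[O+]=C1C=C[C@@H](C(=O)c2ccccc2)[C@H](OC(C)=O)[C@@]1(O[SiH](C(C)C)C(C)C)COC(=O)c3ccccc3.[O-]S(=O)(=O)C(F)(F)F | intermediate
9 | C6 O-[diisopropyl(trifluoromethanesulfonyloxy)silyl] ether of 10 | CO[C@H]1C=C[C@@H](C(=O)c2ccccc2)[C@H](OC(C)=O)[C@@]1(O[Si](OS(=O)(=O)C(F)(F)F)(C(C)C)C(C)C)COC(=O)c3ccccc3 | intermediate
10 | [(1R,2S,3R,6S)-2-acetoxy-3-benzoyl-1-hydroxy-6-methoxycyclohex-4-en-1-yl]methyl benzoate | CO[C@H]1C=C[C@@H](C(=O)c2ccccc2)[C@H](OC(C)=O)[C@@]1(O)COC(=O)c3ccccc3 | intermediate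
11 | [(1R,2S,3R,6S)-2-acetoxy-3-(benzoyloxy)-1-hydroxy-6-methoxycyclohex-4-en-1-yl]methyl benzoate | CO[C@H]1C=C[C@@H](OC(=O)c2ccccc2)[C@H](OC(C)=O)[C@@]1(O)COC(=O)c1ccccc1 | target

Total step count: 5. Longest linear sequence: 4 steps (step 1, then 3, 4, 5; step 2 feeds step 3).

Steps most likely to fail

Step 4. The cation formed on bridge opening may lose a proton at C4 and aromatise, or hydride may reach C1 intermolecularly from the face anti to the C6 oxygen. The fallback uses known chemistry only and sets out from 7. Hydrolytic opening of the bridged ketal (PPTS, acetone/H2O, 0 °C) should give the 6-hydroxycyclohex-2-enone F1. Hydroxyl-directed 1,2-reduction (Me4NBH(OAc)3, AcOH/MeCN, −30 °C) should deliver hydride from the face of the C6 hydroxyl and give the trans-diol F2. Selective O-methylation of the secondary allylic hydroxyl (MeOTf, 2,6-di-tert-butyl-4-methylpyridine, CH2Cl2, 0 °C) then gives 10, where the route is rejoined.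

Step 3. The Lewis acid may ionise the furfuryl benzoate or divert the furan into conjugate alkylation at its free α-position, or facial selectivity may be poor. The fallback sets out from 4 and 6. Cycloaddition without Lewis acid at 10–12 kbar (CH2Cl2, room temperature) should give 7 as a racemate, that is, mixed with the mirror-image adduct F3. Step 4 applied to the mixture passes through the mirror-image oxocarbenium triflate F4 and the mirror-image silyl triflate F5 and gives 10 mixed with the mirror-image ketone F6. Preparative HPLC on a cellulose-based chiral stationary phase separates the two, and 10 rejoins the route at step 5.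

Step 5. The peracid may epoxidise C2=C3 under direction of the free C6 hydroxyl, with transannular attack of that hydroxyl, faster than it oxidises the ketone. The fallback sets out from 7. In step 4 the silyl triflate 9 is quenched with MeOH/Et3N instead of HF·pyridine, and the methoxydiisopropylsilyl ether F7 is isolated. Baeyer–Villiger oxidation of F7 (mCPBA, NaHCO3, CH2Cl2) should give the silyl-protected benzoate F8 with no directing hydroxyl present. HF·pyridine (THF, 0 °C) then gives 11.

Further compounds
F1 | step 4 | 6-hydroxycyclohex-2-enone: C4 benzoyl, C5 acetoxy, C6 hydroxy and benzoyloxymethyl, C4–C6 configured as in 10 | O=C1C=C[C@@H](C(=O)c2ccccc2)[C@H](OC(C)=O)[C@@]1(O)COC(=O)c3ccccc3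
F2 | step 4 | [(1R,2S,3R,6S)-2-acetoxy-3-benzoyl-1,6-dihydroxycyclohex-4-en-1-yl]methyl benzoate | O[C@H]1C=C[C@@H](C(=O)c2ccccc2)[C@H](OC(C)=O)[C@@]1(O)COC(=O)c3ccccc3
F3 | step 3 | enantiomer of 7, (1R,4R,5S,6R) | COC1=C[C@@H]2[C@H](C(=O)c3ccccc3)[C@@H](OC(C)=O)[C@@]1(COC(=O)c4ccccc4)O2
F4 | step 3 | enantiomer of oxocarbenium triflate 8 | C[O+]=C1C=C[C@H](C(=O)c2ccccc2)[C@@H](OC(C)=O)[C@]1(O[SiH](C(C)C)C(C)C)COC(=O)c3ccccc3.[O-]S(=O)(=O)C(F)(F)F
F5 | step 3 | enantiomer of silyl triflate 9 | CO[C@@H]1C=C[C@H](C(=O)c2ccccc2)[C@@H](OC(C)=O)[C@]1(O[Si](OS(=O)(=O)C(F)(F)F)(C(C)C)C(C)C)COC(=O)c3ccccc3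
F6 | step 3 | enantiomer of 10, (1S,2R,3S,6R) | CO[C@@H]1C=C[C@H](C(=O)c2ccccc2)[C@@H](OC(C)=O)[C@]1(O)COC(=O)c3ccccc3
F7 | step 5 | C6 O-[diisopropyl(methoxy)silyl] ether of 10 | CO[C@H]1C=C[C@@H](C(=O)c2ccccc2)[C@H](OC(C)=O)[C@@]1(O[Si](OC)(C(C)C)C(C)C)COC(=O)c3ccccc3
F8 | step 5 | C6 O-[diisopropyl(methoxy)silyl] ether of 11 | CO[C@H]1C=C[C@@H](OC(=O)c2ccccc2)[C@H](OC(C)=O)[C@@]1(O[Si](OC)(C(C)C)C(C)C)COC(=O)c3ccccc3
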